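The overall equation cannot have used up either reagent in cedar by its last reading: at 72 min target equals 61.7% of the substrate charged and 41.2% of the partner charged, and both shares lie below full use.

| flask | substrate | partner | time |
|---|---|---|---|
| cedar | 150 mM | 225 mM |  |
| alder | 60.0 mM | 135 mM |  |
| larch | 150 mM | 340 mM |  |
| maple | 300 mM | 225 mM |  |
| birch | 150 mM | 225 mM | 220 min |

| run | time / min | [target] / mM |
|---|---|---|
| cedar run | 10 | 66.8 |
| cedar run | 21 | 81.0 |
| cedar run | 31 | 86.3 |
| cedar run | 41 | 89.4 |
| cedar run | 51 | 91.7 |
| cedar run | 62 | 92.1 |
| cedar run | 72 | 92.6 |
| alder run | 10 | 15.2 |
| alder run | 21 | 24.2 |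
| alder run | 31 | 27.6 |
| alder run | 41 | 30.1 |
| alder run | 51 | 31.3 |
| alder run | 62 | 32.3 |
| alder run | 72 | 32.5 |
| larch run | 10 | 104.8 |
| larch run | 21 | 117.6 |
| larch run | 31 | 121.1 |
| larch run | 41 | 121.9 |
| larch run | 51 | 122.9 |
| larch run | 62 | 122.6 |
| larch run | 72 | 122.1 |
| maple run | 10 | 94.7 |
| maple run | 21 | 110.5 |
| maple run | 31 | 116.4 |
| maple run | 41 | 120.1 |
| maple run | 51 | 122.0 |
| maple run | 62 | 123.5 |
| maple run | 72 | 124.6 |

(each reading ± 0.4 mM)

- Overall: substrate + partner -> target.
- Constant volume, constant temperature.
- "The second partner" is partner.
- An order is taken over about fifteen percent of the charge, up and down.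

- apparent order in [substrate] of the starting rate, round the charge of the cedar run (the rate where two percent of its substrate have turned into target) (one fixed amount of target, the same in the runs compared)
- apparent order in [partner] of the starting rate, round the charge of the cedar run (the rate where two percent of its substrate have turned into target)
- target in the birch run at 220 min, as a share of the substrate charged

Cedar's rate, as a share of its substrate charge, is 0.0445 /min on average up to the first reading. It then falls between successive readings by factors of 5.17, 2.44 and 1.71.

The closing time is 7.83 min for cedar: the time in which the gap between target and its last reading shrinks by a factor e, if the rate falls in steady proportion. The same reckoning gives 15.9 min for alder, 5.12 min for larch and 7.01 min for maple. Last reading over closing time estimates a starting rate, 0.0789 /min of the charge for cedar.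

My own reckoning compares these rates and gives orders of 0.588 in substrate and 1.70 in partner. With these orders, the shares that the overall equation leaves at cedar's last reading slow cedar by a factor of 4.33. Cedar's readings show a factor of 64.7 from the average rate up to the first reading to the average rate over the last stretch, so on this reckoning the overall equation does not account for the accumulated slowing.

Birch repeats cedar's charge, and 220 min is 28.1 closing times, so my number is cedar's last share, 61.7%.

The forecast gives 0.75, 2.1 and 62.3%, each higher than my number. Its reading of the stall is “which suggests the active species dies”.

The flask ran by these steps:

    substrate + 2 partner → target + partner (2.616 /M²/min)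
    partner → lost reagent (0.005844 /min)
    2 substrate → homo dimer (0.3468 /M/min)

It gives 1.0 in substrate, 2.1 in partner and 63.8% for birch. Maple, with twice cedar's substrate, runs at 2.0 times cedar's rate where the same amount of target has been made. Birch stands 2.1 percentage points above cedar's last share, although 28.1 closing times have passed. Alder's closing time of 15.9 min puts target at half of its substrate charge at 40.7 min, and the alder flask reaches that share at 41.8 min.

All runs were generated by integration for substances that don't exist; scatter was added.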